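- 4 questions stood before me, and the flasks lay at two ends: cold ones still growing at the stop, hot ones already on a plateau.

| flask | solid monomer | initiator | temperature | remark | time |
|---|---|---|---|---|---|
| birch | 1.1 M | 0.5 mol% | −5 °C | run made earlier |  |
| alder | 1.8 M | 0.5 mol% | 25 °C | run made earlier |  |
| maple | 0.80 M | 0.75 mol% | −5 °C | run made earlier |  |
| Saturday's | 0.80 M | 0.5 mol% | 50 °C |  | 2.0 h |
| Tuesday's | 0.80 M | 0.5 mol% | 0 °C |  | 2.0 h |
| Monday's | 0.80 M | 0.5 mol% | 25 °C |  | 2.0 h |

| run | time / h | monomer in chains / % | solid monomer / % |
|---|---|---|---|
| birch | 1.50 | 14.2 | 77.1 |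
| birch | 2.50 | 24.3 | 66.7 |
| birch | 5.00 | 52.6 | 37.1 |
| birch | 10.0 | 96.2 | 0.5 |
| birch | 20.0 | 95.9 | 0.2 |
| alder | 0.333 | 23.4 | 70.7 |
| alder | 1.00 | 80.8 | 11.6 |
| alder | 1.50 | 94.9 | 0 |
| alder | 3.00 | 95.7 | 0.7 |
| alder | 5.00 | 96.5 | 0 |
| maple | 1.50 | 21.4 | 67.4 |
| maple | 2.50 | 35.7 | 50.5 |
| maple | 5.00 | 77.8 | 8.6 |
| maple | 10.0 | 96.6 | 0 |
| maple | 20.0 | 96.2 | 0 |

(each reading ± 0.5 percentage points)

- in percentages every species weighs as the solid monomer in it: one self-condensation product counts as two
- for monomer in chains the idle complex is counted in
- as a solid, counted per litre of solution: solid monomer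
- the numbers in the tables scatter with a standard deviation of 0.5 percentage points
- steps that have been proposed: free monomer + initiator -> living end + monomer in chains; free monomer + living end -> monomer in chains + living end; initiator + monomer in chains <-> idle complex; 2 free monomer -> self-condensation product; solid monomer <-> free monomer
- at the start none of the solid monomer is in solution

- which flask leads in amount of monomer in chains, in percent of the solid monomer charged ("all alike" within 1.5 percentage points) (Saturday's / Tuesday's / Monday's / all alike)
- how much monomer in chains is there at the end, in percent of the solid monomer charged: Saturday's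
- how much monomer in chains is there at the end, in percent of the solid monomer charged: Tuesday's
- how much monomer in chains is there at the end, in percent of the solid monomer charged: Monday's

- From the last readings of the runs I read the plateaus of monomer in chains: alder at 25 °C 95.7%, birch at −5 °C 96.1%, and I took the missing part as self-condensation product.
- Before reckoning, I tested these readings. Saturday's lies 0.833 of the birch-to-alder temperature span beyond alder, so a shift of 0.5 percentage points in alder's plateau moves Saturday's loss ratio by 21.3%. The same shift in birch's moves it by 10.5%, so alder's plateau counts more than birch's.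
- At 25 °C, alder's early growth of 0.861 /h gave me an estimate of 1.11 h to fill its plateau, less than the 2.0 h of Monday's flask.
- My waste number (a selectivity factor turned upside down) is the plateau ratio of self-condensation product to monomer in chains, times initiator charged per litre. Birch gave 0.226 mM, maple 0.224 mM, alder 0.404 mM. The same factor per degree gave 0.656 mM at 50 °C.
- With 4.00 mM of initiator, I expected Monday's 90.8% and Saturday's 85.9%. For Tuesday's, birch's growth of 0.110 /h, carried per degree toward alder's, gave 30.9%.
- The forecast, higher than mine on none of these, said Monday's, with 85.5%, 28% and 90%, on this ground: “Their plateaus are set by the roughly 4 % loss to self-condensation”.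
- The flasks gave Monday's first: Saturday's 85.9%, Tuesday's 33.0%, Monday's 91.7%.

    free monomer + initiator → living end + monomer in chains (k = 0.130 /M/s, Ea = 44.0 kJ/mol)
    free monomer + living end → monomer in chains + living end, rate k2*[living end]*[free monomer] (k = 0.709 /M/s, Ea = 36.0 kJ/mol)
    initiator + monomer in chains ⇌ idle complex, settled at all times (K = 94.0 /M, ΔH = −47.0 kJ/mol)
    2 free monomer → self-condensation product (k = 0.00142 /M/s, Ea = 63.0 kJ/mol)
    solid monomer ⇌ free monomer, rate k5*(cs5 - [free monomer]) while solid is left; crystals form when [free monomer] > cs5 (solubility = 0.0910 M, k = 0.0403 /s)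
    (constants at 25 °C)

- Saturday's ended with 14.1% self-condensation product, a waste number of 0.656 mM beside my 0.656 mM. The neighbour is Saturday's flask with 0.12 mol% of initiator, or 0.960 mM. The waste number puts its ratio at 0.683 and its monomer in chains at 59.4%. That flask gave 57.1%, with 42.9% self-condensation product, a waste number of 0.720 mM.

The numbers in the tables are calculated from invented constants; the scatter is artificial.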